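Remark: lignan numbering is used throughout. C7, C8 and C9 are the propane chain, ring A is the 4-hydroxy-3-methoxyphenyl ring on C7, and ring B is the 2,6-dimethoxy-4-(3-hydroxypropenyl)phenyl ring bound to the C8 oxygen. TBS = tert-butyldimethylsilyl, TBDPS = tert-butyldiphenylsilyl.

## The problem

Target 15 is the threo-(7S,8S) isomer of guaiacylglycerol 8-O-4' sinapyl alcohol ether. It is an open-chain arylglycerol with ring A on C7 and hydroxyls on C7 and C9, and its C8 oxygen is the phenolic oxygen of a sinapyl alcohol unit (ring B). No ring has to be closed. The work lies in building the C7–C8–C9 chain with the aryl ether on C8 and in setting two adjacent stereocentres, the benzylic carbinol C7 (S) and the aryloxy methine C8 (S), in the syn relation and in one absolute sense. The centres are 1,2-related, so a preset C8 can steer an addition to a C7 carbonyl. A preset C7 could only steer C8 through a substitution at a crowded secondary carbon. Ring B is electron-rich and carries two ortho methoxy groups, which excludes SNAr and makes a late O-arylation at C8 difficult, so the C8–O bond is best made with the phenol as nucleophile. The molecule is fragile in three ways: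
- the 4-hydroxybenzyl alcohol at C7 ionises to a quinone methide under acid or hot base, which would scramble C7;
- the 4-oxygenated cinnamyl alcohol is acid-labile, and its E-alkene forbids hydrogenolytic protecting groups;
- every C7 carbonyl intermediate has an acidic C8–H.

The enabling feature is that C8 with its aryloxy oxygen and C9 with its hydroxyl reproduce C2 and C3 of glyceric acid. The C8 oxygen is twisted out of the plane of ring B by the two ortho methoxy groups and sits alpha to C7, so an (S)-2-aryloxy aldehyde can hold divalent magnesium in a five-membered chelate and pass its configuration on to C7 when ring A arrives as a nucleophile.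

## Retrosynthesis

**15 from 14 (three O–Si bonds).** The phenol of ring A, the cinnamyl hydroxyl and the C9 hydroxyl are masked as silyl ethers in 14 and released together by fluoride. Benzyl-type groups are excluded by the alkene and acid-labile groups by the benzylic and cinnamyl alcohols. Compound 14 has the full skeleton and both stereocentres, so the last step only has to cleave Si–O bonds without ionising C7.

**14 from 10 and 13 (the bond from C7 to C1 of ring A).** This cut removes ring A and the C7 stereocentre in one stroke and leaves aldehyde 10 with the single stereocentre C8. The neighbouring cuts are less attractive: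
- cutting C8–O at this stage would call for substitution at C8 next to a benzylic carbinol, or for arylation with a hindered, electron-rich arene;
- cutting C7–C8 as an aldol would have to set both centres at once with an auxiliary.

The forward reaction must deliver the aryl group of Grignard reagent 13 to aldehyde 10 in the syn sense and must not epimerise C8.

**13 from 12 from 11.** The nucleophile needs only a phenol protecting group that survives magnesium and falls to fluoride. Silylation of 4-bromo-2-methoxyphenol 11 gives bromide 12, and magnesium insertion gives 13.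

**10 from 9 (oxidation level at C7).** The aldehyde is configurationally labile, so it is stored as methyl ester 9 and released by a partial hydride reduction just before use. Ester 9 has the same atoms and the same stereocentre. The forward step must stop at the aldehyde and stay cold.

**9 from 5 and 8 (the C8–O bond).** Cutting the aryl ether at the alkyl side gives phenol 5 and the glycerate-derived hydroxy ester 8. The forward reaction is a Mitsunobu etherification, which inverts (R)-8 into (S)-9. The ring B side cannot be the electrophile, so this is the only realistic polarity. The precursors are an achiral phenol and a two-step chiral-pool ester. The reaction must tolerate a di-ortho-substituted phenol and must not racemise the alpha-carbon.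

**8 from 7 from 6.** The primary hydroxyl of methyl (R)-glycerate 7 takes the bulky TBDPS group selectively. The TBDPS group is chosen because it is a poor donor for magnesium. Diol 7 comes from the commercial acetonide 6 by acetal hydrolysis.

**5 from 4, 3, 2 and 1.** Phenol 5 is sinapyl alcohol 3 with only its aliphatic hydroxyl silylated. It is reached through the bis-silyl ether 4 and selective cleavage of the aryl silyl ether. Sinapyl alcohol 3 comes from syringaldehyde 1 by Wittig olefination to ethyl sinapate 2 and 1,2-reduction, which fixes the E-alkene at the start.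

## Roads not taken

**Alternative 1:** The cut is the bond from the C8 oxygen to C4' of ring B, made last on a chain that already has both stereocentres.
- Forward key step: the sodium alkoxide (NaOtBu) of the silylene-bridged alcohol A1, (4S,5S)-2,2-di-tert-butyl-4-[3-methoxy-4-(triisopropylsilyloxy)phenyl]-1,3,2-dioxasilinan-5-ol, would exchange onto the trivalent iodine of the unsymmetrical diaryliodonium tosylate A2, which bears the ring B aryl group and a 2,4,6-trimethoxyphenyl dummy. Ligand coupling would give aryl ether A3 with retention at C8, because no bond to C8 is broken.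
- Merits: both stereocentres of A1 would come from one catalytic asymmetric dihydroxylation (K2OsO2(OH)4 with a cinchona ligand) of the ring A cinnamyl double bond. Syn addition to an E-alkene guarantees the threo relation. In certainty of relative configuration this road is better than the chosen one.
- Weak points: the aryl group to be transferred is electron-rich and di-ortho-methoxylated, exactly like the dummy ligand, so the electronic and steric bias that normally decides which aryl leaves iodine is lost. Secondary alkoxides are also oxidised to ketones by such salts. The acrylate of A2 is open to conjugate addition of alkoxide. Making A2 means oxidising an electron-rich, alkene-bearing arene at iodine. After the coupling, the acrylate still has to be reduced and two different silicon groups removed.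
- Comparison: the chosen plan has the less certain stereocontrol. Against that, each of its steps is a reaction type of established scope on its substrate class, and its weak point yields separable diastereomers that can be corrected. A failed aryl transfer yields nothing.

**Alternative 2:** The cut is the C7–H bond, with C8 left stereochemically mobile until the same step.
- Forward key step: the racemic beta-keto ester A4, ethyl 2-{4-[(E)-3-ethoxy-3-oxoprop-1-enyl]-2,6-dimethoxyphenoxy}-3-[3-methoxy-4-(pivaloyloxy)phenyl]-3-oxopropanoate, would be reduced by RuCl(p-cymene)[(R,R)-TsDPEN] (divalent ruthenium) in HCO2H/Et3N while C8 racemises through the enol. This would give the syn hydroxy ester A5 with both centres set.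
- Merits: one iBu2AlH treatment of A5 would reduce both esters and remove the pivalate to give 15. This is the shortest road and the only one that sets both centres catalytically. In step economy it is clearly better than the chosen plan.
- Weak points: absolute and relative configuration rest on a single catalyst–substrate match. Dynamic kinetic reductions of this kind are established for alpha-alkoxy and alpha-amido keto esters. The very bulky 2,6-dimethoxyaryloxy group next to the ketone is a different steric situation. Any shortfall in enantioselectivity appears as the enantiomer, which chromatography does not remove.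
- Comparison: the chosen plan is longer. It sets against this a C8 configuration bought from the chiral pool, so that only one diastereoselection is at risk and its errors are separable diastereomers.

**Alternative 3:** The cut is the C8–C9 bond.
- Forward key step: the (Z)-trimethylsilyl enol ether A6 of the 2-aryloxy-1-arylethanone would react with aqueous formaldehyde under Sc(OTf)3 (trivalent scandium) and a chiral 2,2'-bipyridine diol ligand. This would give the (S)-hydroxymethyl ketone A7.
- Merits: the carbon skeleton comes from very simple pieces, C9 arrives unprotected, and no chiral-pool or Mitsunobu steps are needed. The road is no longer than the chosen one.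
- Weak points: only C8 is set. C7 then needs a second, substrate-controlled ketone reduction. A7 is a beta-hydroxy ketone whose C8–H lies between an aryl ketone and an aryloxy group, so epimerisation, retro-aldol cleavage and dehydration to the enone are all open. The hydroxymethylation is best established for alpha-alkyl enol ethers. An alpha-aryloxy enol ether with a bulky ring B, which must also be a single Z isomer and survive water, is outside that range.
- Comparison: the chosen plan has one uncertain selectivity event and one labile intermediate, which is used at once. This road has two selectivity events and a labile intermediate that must be carried through a further step.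

Key step: step 11

Step 1
Reactants: 1 syringaldehyde (4-hydroxy-3,5-dimethoxybenzaldehyde)
Product: 2 ethyl (2E)-3-(4-hydroxy-3,5-dimethoxyphenyl)prop-2-enoate (ethyl (E)-sinapate)
Conditions: Ph3P=CHCO2Et (1.2 equiv), toluene, 110 °C
Reagents that add atoms: ethyl (triphenylphosphoranylidene)acetate, CCOC(=O)C=P(c1ccccc1)(c1ccccc1)c1ccccc1
Why: Wittig olefination with a stabilised ylide, which tolerates the free phenol and gives the E-alkene under the usual control of ester-stabilised ylides.

Step 2
Reactants: 2 ethyl (E)-sinapate
Product: 3 4-[(1E)-3-hydroxyprop-1-en-1-yl]-2,6-dimethoxyphenol (sinapyl alcohol)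
Conditions: iBu2AlH (4 equiv), toluene, −78 to 0 °C; aq. potassium sodium tartrate
Reagents that add atoms: none
Why: 1,2-reduction of an alpha,beta-unsaturated ester to the allylic alcohol by an aluminium hydride; one equivalent is consumed by the phenol and the E-alkene is not touched.

Step 3
Reactants: 3 sinapyl alcohol
Product: 4 tert-butyl{4-[(1E)-3-(tert-butyldimethylsilyloxy)prop-1-en-1-yl]-2,6-dimethoxyphenoxy}dimethylsilane
Conditions: TBSCl (2.5 equiv), imidazole (5 equiv), DMF, rt
Reagents that add atoms: tert-butyldimethylsilyl chloride, CC(C)(C)[Si](C)(C)Cl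
Why: Standard imidazole-promoted silylation of both hydroxyls; exhaustive silylation avoids the poor discrimination between a phenol and a primary alcohol.

Step 4
Reactants: 4 bis-silyl ether of sinapyl alcohol
Product: 5 4-[(1E)-3-(tert-butyldimethylsilyloxy)prop-1-en-1-yl]-2,6-dimethoxyphenol
Conditions: K2CO3 (1.2 equiv), MeOH, 0 °C to rt; aq. NH4Cl
Reagents that add atoms: none
Why: Selective methanolysis of an aryl silyl ether; phenoxide is a far better leaving group from silicon than alkoxide, so the allylic TBS ether should stay.

Step 5
Reactants: 6 methyl (4R)-2,2-dimethyl-1,3-dioxolane-4-carboxylate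
Product: 7 methyl (2R)-2,3-dihydroxypropanoate (methyl (R)-glycerate)
Conditions: AcOH–H2O (4:1), rt; evaporation with toluene
Reagents that add atoms: none
Why: Acid-catalysed acetal hydrolysis; no bond to the stereocentre is broken and the methyl ester survives dilute acetic acid.

Step 6
Reactants: 7 methyl (R)-glycerate
Product: 8 methyl (2R)-3-(tert-butyldiphenylsilyloxy)-2-hydroxypropanoate
Conditions: TBDPSCl (1.05 equiv), imidazole, CH2Cl2, 0 °C
Reagents that add atoms: tert-butyldiphenylsilyl chloride, CC(C)(C)[Si](Cl)(c1ccccc1)c1ccccc1
Why: Selective silylation of the primary hydroxyl by a bulky silyl chloride; the secondary hydroxyl next to the ester is hindered and less nucleophilic.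

Step 7
Reactants: 5 4-[(1E)-3-(tert-butyldimethylsilyloxy)prop-1-en-1-yl]-2,6-dimethoxyphenol; 8 methyl (2R)-3-(tert-butyldiphenylsilyloxy)-2-hydroxypropanoate
Product: 9 methyl (2S)-2-{4-[(E)-3-(tert-butyldimethylsilyloxy)prop-1-enyl]-2,6-dimethoxyphenoxy}-3-(tert-butyldiphenylsilyloxy)propanoate
Conditions: PPh3, iPrO2C–N=N–CO2iPr (DIAD), THF, 0 °C to rt
Reagents that add atoms: none
Why: Mitsunobu etherification of an alpha-hydroxy ester with a phenol of pKa about 10; SN2 displacement of the alkoxyphosphonium ion inverts C8 from R to S, and the substrate has no acidic beta-hydrogen through which elimination could compete.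

Step 8
Reactants: 9 methyl (2S)-2-aryloxy-3-(tert-butyldiphenylsilyloxy)propanoate
Product: 10 (2S)-2-{4-[(E)-3-(tert-butyldimethylsilyloxy)prop-1-enyl]-2,6-dimethoxyphenoxy}-3-(tert-butyldiphenylsilyloxy)propanal
Conditions: iBu2AlH (1.1 equiv), CH2Cl2, −78 °C; MeOH at −78 °C, then aq. potassium sodium tartrate; crude aldehyde dried cold and used at once
Reagents that add atoms: none
Why: Partial reduction of an alpha-alkoxy ester; the aluminium hemiacetal is held by the neighbouring aryloxy oxygen at −78 °C and collapses to the aldehyde only on work-up, and the base-free, cold handling protects the C8 configuration.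

Step 9
Reactants: 11 4-bromo-2-methoxyphenol
Product: 12 (4-bromo-2-methoxyphenoxy)(tert-butyl)dimethylsilane
Conditions: TBSCl (1.1 equiv), imidazole, DMF, rt
Reagents that add atoms: tert-butyldimethylsilyl chloride, CC(C)(C)[Si](C)(C)Cl
Why: Standard phenol silylation; the silyl ether removes the acidic proton and is inert to magnesium.

Step 10
Reactants: 12 (4-bromo-2-methoxyphenoxy)(tert-butyl)dimethylsilane
Product: 13 [4-(tert-butyldimethylsilyloxy)-3-methoxyphenyl]magnesium bromide (solution in Et2O, titrated and used directly)
Conditions: Mg turnings (I2 cat.), Et2O, 35 °C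
Reagents that add atoms: magnesium, [Mg]
Why: Grignard formation by insertion of zerovalent magnesium into the aryl C–Br bond; the silyloxy group is para to the metal, so no silyl migration is possible, and Et2O keeps THF out of the next step.

Step 11
Reactants: 10 (2S)-2-aryloxy-3-(tert-butyldiphenylsilyloxy)propanal; 13 [4-(tert-butyldimethylsilyloxy)-3-methoxyphenyl]magnesium bromide
Product: 14 (1S,2S)-2-{4-[(E)-3-(tert-butyldimethylsilyloxy)prop-1-enyl]-2,6-dimethoxyphenoxy}-1-[4-(tert-butyldimethylsilyloxy)-3-methoxyphenyl]-3-(tert-butyldiphenylsilyloxy)propan-1-ol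
Conditions: MgBr2·OEt2 (2 equiv), CH2Cl2, −78 °C, 20 min; then 13 (1.5 equiv, Et2O), −78 °C; aq. NH4Cl
Reagents that add atoms: none
Why: Pre-complexation with MgBr2·OEt2 in weakly coordinating CH2Cl2 ties the C7 carbonyl oxygen and the C8 aryloxy oxygen of 10 to one divalent magnesium in a five-membered chelate, and the aryl group of 13 is then transferred to the carbonyl carbon in a polar 1,2-addition that forms the bond from C7 to C1 of ring A. The closest known reaction type is the chelation-controlled (Cram chelate) addition of Grignard reagents to alpha-alkoxy aldehydes, which gives syn 1,2-diol monoethers; here the donor is an aryl ether, a less common but not a new case. No ring is closed. The new stereocentre C7 is controlled by C8: the chelate locks the C7–C8 rotamer, the CH2OTBDPS group covers one face and the aryl group enters past the C8 hydrogen, which for (S)-C8 gives (7S), the syn (threo) alcohol. The selectivity needed is syn (chelate) over anti (polar Felkin–Anh), and three features of the substrate secure it: the C8 oxygen is twisted out of conjugation with ring B by the two ortho methoxy groups and is a better donor than an ordinary aryl ether oxygen, one ortho methoxy oxygen can fill a third coordination site, and the bulky, weakly basic TBDPS ether at O9 cannot form the six-membered chelate that would lead to the anti product. Excess MgBr2, the absence of THF and −78 °C keep the chelate populated and should make aryl transfer faster than enolisation at C8.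

Step 12
Reactants: 14 tris-silyl ether
Product: 15 (1S,2S)-1-(4-hydroxy-3-methoxyphenyl)-2-{4-[(1E)-3-hydroxyprop-1-en-1-yl]-2,6-dimethoxyphenoxy}propane-1,3-diol (target)
Conditions: Bu4NF (4 equiv), AcOH (4 equiv), THF, 0 °C to rt
Reagents that add atoms: none
Why: Fluoride-driven cleavage of the aryl TBS, allyl TBS and primary TBDPS ethers in one operation; acetic acid buffers the liberated phenoxide so that C7 is not ionised through a quinone methide, and no bond to C7 or C8 is broken.

## Compound list

1 | syringaldehyde (4-hydroxy-3,5-dimethoxybenzaldehyde) | COc1cc(C=O)cc(OC)c1O | starting material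
2 | ethyl (2E)-3-(4-hydroxy-3,5-dimethoxyphenyl)prop-2-enoate | CCOC(=O)/C=C/c1cc(OC)c(O)c(OC)c1 | intermediate
3 | 4-[(1E)-3-hydroxyprop-1-en-1-yl]-2,6-dimethoxyphenol (sinapyl alcohol) | OC/C=C/c1cc(OC)c(O)c(OC)c1 | intermediate
4 | tert-butyl{4-[(1E)-3-(tert-butyldimethylsilyloxy)prop-1-en-1-yl]-2,6-dimethoxyphenoxy}dimethylsilane | COc1cc(/C=C/CO[Si](C)(C)C(C)(C)C)cc(OC)c1O[Si](C)(C)C(C)(C)C | intermediate
5 | 4-[(1E)-3-(tert-butyldimethylsilyloxy)prop-1-en-1-yl]-2,6-dimethoxyphenol | COc1cc(/C=C/CO[Si](C)(C)C(C)(C)C)cc(OC)c1O | intermediate
6 | methyl (4R)-2,2-dimethyl-1,3-dioxolane-4-carboxylate | COC(=O)[C@H]1COC(C)(C)O1 | starting material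
7 | methyl (2R)-2,3-dihydroxypropanoate | COC(=O)[C@H](O)CO | intermediate
8 | methyl (2R)-3-(tert-butyldiphenylsilyloxy)-2-hydroxypropanoate | COC(=O)[C@H](O)CO[Si](c1ccccc1)(c1ccccc1)C(C)(C)C | intermediate
9 | methyl (2S)-2-{4-[(E)-3-(tert-butyldimethylsilyloxy)prop-1-enyl]-2,6-dimethoxyphenoxy}-3-(tert-butyldiphenylsilyloxy)propanoate | COC(=O)[C@H](CO[Si](c1ccccc1)(c1ccccc1)C(C)(C)C)Oc1c(OC)cc(/C=C/CO[Si](C)(C)C(C)(C)C)cc1OC | intermediate
10 | (2S)-2-{4-[(E)-3-(tert-butyldimethylsilyloxy)prop-1-enyl]-2,6-dimethoxyphenoxy}-3-(tert-butyldiphenylsilyloxy)propanal | O=C[C@H](CO[Si](c1ccccc1)(c1ccccc1)C(C)(C)C)Oc1c(OC)cc(/C=C/CO[Si](C)(C)C(C)(C)C)cc1OC | intermediate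
11 | 4-bromo-2-methoxyphenol | COc1cc(Br)ccc1O | starting material
12 | (4-bromo-2-methoxyphenoxy)(tert-butyl)dimethylsilane | COc1cc(Br)ccc1O[Si](C)(C)C(C)(C)C | intermediate
13 | [4-(tert-butyldimethylsilyloxy)-3-methoxyphenyl]magnesium bromide | COc1cc([Mg]Br)ccc1O[Si](C)(C)C(C)(C)C | intermediate
14 | (1S,2S)-2-{4-[(E)-3-(tert-butyldimethylsilyloxy)prop-1-enyl]-2,6-dimethoxyphenoxy}-1-[4-(tert-butyldimethylsilyloxy)-3-methoxyphenyl]-3-(tert-butyldiphenylsilyloxy)propan-1-ol | COc1cc([C@H](O)[C@H](CO[Si](c3ccccc3)(c3ccccc3)C(C)(C)C)Oc2c(OC)cc(/C=C/CO[Si](C)(C)C(C)(C)C)cc2OC)ccc1O[Si](C)(C)C(C)(C)C | intermediate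
15 | (1S,2S)-1-(4-hydroxy-3-methoxyphenyl)-2-{4-[(1E)-3-hydroxyprop-1-en-1-yl]-2,6-dimethoxyphenoxy}propane-1,3-diol | COc1cc([C@H](O)[C@H](CO)Oc2c(OC)cc(/C=C/CO)cc2OC)ccc1O | target

## Step count and risks

Total step count: 12. Longest linear sequence: 8 steps (steps 1, 2, 3, 4, 7, 8, 11 and 12).

**Step 11 (key step).** The likely failure is poor facial selectivity. The aryl ether oxygen is a weaker donor than an alkyl ether oxygen, so the open polar Felkin–Anh pathway may compete and lead to the C7 epimer. Enolisation of the chelated aldehyde by the basic Grignard reagent would also erode C8. The fallback sets out from 10 and comes back at 14.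
- The addition of 13 to 10 is run in THF without Lewis acid and with no regard to the facial outcome.
- The mixture of 14 and its C7 epimer, (1R,2S)-2-{4-[(E)-3-(tert-butyldimethylsilyloxy)prop-1-enyl]-2,6-dimethoxyphenoxy}-1-[4-(tert-butyldimethylsilyloxy)-3-methoxyphenyl]-3-(tert-butyldiphenylsilyloxy)propan-1-ol F1, is oxidised with Dess–Martin periodinane and NaHCO3 in CH2Cl2.
- This gives the single ketone (2S)-2-{4-[(E)-3-(tert-butyldimethylsilyloxy)prop-1-enyl]-2,6-dimethoxyphenoxy}-1-[4-(tert-butyldimethylsilyloxy)-3-methoxyphenyl]-3-(tert-butyldiphenylsilyloxy)propan-1-one F2.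
- Li(sBu)3BH in THF at −78 °C should reduce F2 under polar Felkin–Anh control, with hydride anti to the aryloxy group and past the C8 hydrogen. Aryl and hydrogen have exchanged roles relative to the Grignard addition, so the Felkin–Anh sense now gives the syn alcohol 14.

**Step 8.** The likely failures are over-reduction to the primary alcohol, if the aluminium hemiacetal collapses before the quench, and loss of C8 configuration during work-up or on silica. The fallback sets out from 9 and comes back at 10.
- LiBH4 in THF reduces the ester fully to (2R)-2-{4-[(E)-3-(tert-butyldimethylsilyloxy)prop-1-enyl]-2,6-dimethoxyphenoxy}-3-(tert-butyldiphenylsilyloxy)propan-1-ol F4, a stable compound that can be purified and stored.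
- Dess–Martin periodinane buffered with NaHCO3 in CH2Cl2 oxidises F4 to 10 immediately before step 11.

**Step 7.** The likely failure is slow displacement at the alkoxyphosphonium ion. The nucleophile is a di-ortho-substituted phenol of modest acidity, and the electrophilic carbon carries the bulky silyloxymethyl group. The reduced azo reagent may then be alkylated instead, or the activated ester may partly racemise. The fallback sets out from 8 and comes back at 9.
- Tf2O and 2,6-lutidine in CH2Cl2 at −78 °C give methyl (2R)-3-(tert-butyldiphenylsilyloxy)-2-(trifluoromethanesulfonyloxy)propanoate F3.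
- The potassium phenoxide of 5 (K2CO3, MeCN, 0 °C) displaces the triflate in an SN2 reaction with inversion to give 9.

**Step 12.** The likely failures are incomplete cleavage of the TBDPS ether under buffered fluoride and, if the buffer is insufficient, base-induced quinone methide formation from the freed ring A phenoxide with scrambling at C7. Separating the polar product from ammonium salts may also cost material. The fallback sets out from 14 and comes back at 15.
- K2CO3 in MeOH removes only the aryl silyl ether and gives 4-[(1S,2S)-2-{4-[(E)-3-(tert-butyldimethylsilyloxy)prop-1-enyl]-2,6-dimethoxyphenoxy}-3-(tert-butyldiphenylsilyloxy)-1-hydroxypropyl]-2-methoxyphenol F5.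
- Et3N·3HF in THF/MeCN, a near-neutral and volatile fluoride source under which the phenol stays protonated, then removes the two alkyl silyl ethers to give 15.

## Further compounds

F1 | step 11 | (1R,2S)-2-{4-[(E)-3-(tert-butyldimethylsilyloxy)prop-1-enyl]-2,6-dimethoxyphenoxy}-1-[4-(tert-butyldimethylsilyloxy)-3-methoxyphenyl]-3-(tert-butyldiphenylsilyloxy)propan-1-ol | COc1cc([C@@H](O)[C@H](CO[Si](c3ccccc3)(c3ccccc3)C(C)(C)C)Oc2c(OC)cc(/C=C/CO[Si](C)(C)C(C)(C)C)cc2OC)ccc1O[Si](C)(C)C(C)(C)C
F2 | step 11 | (2S)-2-{4-[(E)-3-(tert-butyldimethylsilyloxy)prop-1-enyl]-2,6-dimethoxyphenoxy}-1-[4-(tert-butyldimethylsilyloxy)-3-methoxyphenyl]-3-(tert-butyldiphenylsilyloxy)propan-1-one | COc1cc(C(=O)[C@H](CO[Si](c3ccccc3)(c3ccccc3)C(C)(C)C)Oc2c(OC)cc(/C=C/CO[Si](C)(C)C(C)(C)C)cc2OC)ccc1O[Si](C)(C)C(C)(C)C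
F3 | step 7 | methyl (2R)-3-(tert-butyldiphenylsilyloxy)-2-(trifluoromethanesulfonyloxy)propanoate | COC(=O)[C@H](OS(=O)(=O)C(F)(F)F)CO[Si](c1ccccc1)(c1ccccc1)C(C)(C)C
F4 | step 8 | (2R)-2-{4-[(E)-3-(tert-butyldimethylsilyloxy)prop-1-enyl]-2,6-dimethoxyphenoxy}-3-(tert-butyldiphenylsilyloxy)propan-1-ol | OC[C@H](CO[Si](c1ccccc1)(c1ccccc1)C(C)(C)C)Oc1c(OC)cc(/C=C/CO[Si](C)(C)C(C)(C)C)cc1OC
F5 | step 12 | 4-[(1S,2S)-2-{4-[(E)-3-(tert-butyldimethylsilyloxy)prop-1-enyl]-2,6-dimethoxyphenoxy}-3-(tert-butyldiphenylsilyloxy)-1-hydroxypropyl]-2-methoxyphenol | COc1cc([C@H](O)[C@H](CO[Si](c3ccccc3)(c3ccccc3)C(C)(C)C)Oc2c(OC)cc(/C=C/CO[Si](C)(C)C(C)(C)C)cc2OC)ccc1O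
A1 | alternative 1 | (4S,5S)-2,2-di-tert-butyl-4-[3-methoxy-4-(triisopropylsilyloxy)phenyl]-1,3,2-dioxasilinan-5-ol | COc1cc([C@@H]2O[Si](C(C)(C)C)(C(C)(C)C)OC[C@@H]2O)ccc1O[Si](C(C)C)(C(C)C)C(C)C
A2 | alternative 1 | {4-[(E)-3-ethoxy-3-oxoprop-1-enyl]-2,6-dimethoxyphenyl}(2,4,6-trimethoxyphenyl)iodonium 4-methylbenzenesulfonate | CCOC(=O)/C=C/c1cc(OC)c([I+]c2c(OC)cc(OC)cc2OC)c(OC)c1.Cc1ccc(cc1)S(=O)(=O)[O-]
A3 | alternative 1 | ethyl (E)-3-[4-({(4S,5S)-2,2-di-tert-butyl-4-[3-methoxy-4-(triisopropylsilyloxy)phenyl]-1,3,2-dioxasilinan-5-yl}oxy)-3,5-dimethoxyphenyl]acrylate | COc1cc([C@@H]3O[Si](C(C)(C)C)(C(C)(C)C)OC[C@@H]3Oc2c(OC)cc(/C=C/C(=O)OCC)cc2OC)ccc1O[Si](C(C)C)(C(C)C)C(C)C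
A4 | alternative 2 | ethyl 2-{4-[(E)-3-ethoxy-3-oxoprop-1-enyl]-2,6-dimethoxyphenoxy}-3-[3-methoxy-4-(pivaloyloxy)phenyl]-3-oxopropanoate (racemic) | COc1cc(C(=O)C(C(=O)OCC)Oc2c(OC)cc(/C=C/C(=O)OCC)cc2OC)ccc1OC(=O)C(C)(C)C
A5 | alternative 2 | ethyl (2R,3S)-2-{4-[(E)-3-ethoxy-3-oxoprop-1-enyl]-2,6-dimethoxyphenoxy}-3-hydroxy-3-[3-methoxy-4-(pivaloyloxy)phenyl]propanoate | COc1cc([C@H](O)[C@H](C(=O)OCC)Oc2c(OC)cc(/C=C/C(=O)OCC)cc2OC)ccc1OC(=O)C(C)(C)C
A6 | alternative 3 | {[(1Z)-2-{4-[(E)-3-(tert-butyldimethylsilyloxy)prop-1-enyl]-2,6-dimethoxyphenoxy}-1-[3-methoxy-4-(triisopropylsilyloxy)phenyl]ethenyl]oxy}trimethylsilane | COc1cc(/C(O[Si](C)(C)C)=C/Oc2c(OC)cc(/C=C/CO[Si](C)(C)C(C)(C)C)cc2OC)ccc1O[Si](C(C)C)(C(C)C)C(C)C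
A7 | alternative 3 | (2S)-2-{4-[(E)-3-(tert-butyldimethylsilyloxy)prop-1-enyl]-2,6-dimethoxyphenoxy}-3-hydroxy-1-[3-methoxy-4-(triisopropylsilyloxy)phenyl]propan-1-one | COc1cc(C(=O)[C@H](CO)Oc2c(OC)cc(/C=C/CO[Si](C)(C)C(C)(C)C)cc2OC)ccc1O[Si](C(C)C)(C(C)C)C(C)C
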